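**Retrosynthetic overview**

1. Conneotricone 16 comes from its tribenzyl derivative 15 by global hydrogenolysis in the last step.
2. 15 comes from depside 14 by forming the diaryl ether bond O(ring A)–C4(ring B). The ether oxygen sits on the ring B carbon para to the ring B phenol, between the carbon bearing the ester oxygen and the carbon bearing the phthalide CH2. In 14 this carbon is the only C–H of ring B, so anodic oxidation of the ring B phenol can deliver the ring A phenol oxygen only there, closing the seven-membered dioxepinone ring.
3. 14 comes from esterification of the ring A acid 12 with the unchelated 5-OH of the ring B phthalide 6.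
4. 6 comes from atraric acid 1 (one methyl becomes the lactone CH2, the other CH2OBn). 12 comes from 2,6-dihydroxy-4-methylbenzoic acid 7 (benzyl ester, formylation, O-benzylation, Pinnick oxidation).
5. Ring order: phthalide lactone (step 4), then the central seven-membered ring (step 10).

Key step: step 10

Remark on naming: ring A is the methyl-bearing benzene ring, ring B the benzene ring of the phthalide; ring B positions use phthalide numbering (C1 carbonyl, C3 CH2, C4 to C7 aromatic).

Assumption: ring A is drawn from 2,6-dihydroxy-4-methylbenzoic acid (p-orsellinic acid, taken as a catalogue compound) because its carboxyl carbon already lies between the two oxygens and the second carboxyl carbon then enters at a position that symmetry makes unambiguous.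

**Route**

Step 1
Reactants: 1 atraric acid (methyl 2,4-dihydroxy-3,6-dimethylbenzoate)
Product: 2 methyl 2,4-diacetoxy-3,6-dimethylbenzoate
Conditions: Ac2O, pyridine, DMAP (cat.), rt
Reagents that add atoms: acetic anhydride, CC(=O)OC(C)=O
Why: O-acetylation (nucleophilic acyl substitution, DMAP catalysis) caps both phenols, including the chelated one, so that the ring is too electron-poor for ionic bromination in the next step.

Step 2
Reactants: 2 methyl 2,4-diacetoxy-3,6-dimethylbenzoate
Product: 3 methyl 2,4-diacetoxy-3,6-bis(bromomethyl)benzoate
Conditions: NBS (2.2 equiv), AIBN (cat.), PhCF3, 85 °C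
Reagents that add atoms: N-bromosuccinimide, O=C1CCC(=O)N1Br
Why: Wohl–Ziegler radical bromination takes one hydrogen from each of the two benzylic methyl groups, the only weak C–H bonds of the deactivated arene, and both bromomethyl groups are wanted.

Step 3
Reactants: 3 methyl 2,4-diacetoxy-3,6-bis(bromomethyl)benzoate
Product: 4 methyl 2,4-diacetoxy-3,6-bis(acetoxymethyl)benzoate
Conditions: KOAc, DMF, rt to 40 °C
Reagents that add atoms: potassium acetate, CC(=O)[O-].[K+]
Why: Double SN2 displacement of the primary benzylic bromides by acetate gives a defined tetraacetate whose two arms can be unmasked as alcohols in the next step without free HBr.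

Step 4
Reactants: 4 methyl 2,4-diacetoxy-3,6-bis(acetoxymethyl)benzoate
Product: 6 6-[(benzyloxy)methyl]-5,7-dihydroxyisobenzofuran-1(3H)-one, via triol phthalide 5 (not isolated)
Conditions: BnOH (solvent), TsOH·H2O (0.2 equiv), 60 °C
Reagents that add atoms: benzyl alcohol, OCc1ccccc1
Why: Acid-catalysed transesterification should strip the four acetates as benzyl acetate, the hydroxymethyl group ortho to the methyl ester lactonises to the phthalide, and the hydroxymethyl group flanked by two free phenols ionises to an o-quinone-methide-like benzylic cation that the solvent captures as the benzyl ether (SN1 etherification of an o-hydroxybenzyl alcohol), whereas the lactone CH2 is meta to both phenols and cannot ionise.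

Step 5
Reactants: 7 2,6-dihydroxy-4-methylbenzoic acid
Product: 8 benzyl 2,6-dihydroxy-4-methylbenzoate
Conditions: BnBr (1.05 equiv), KHCO3 (1.2 equiv), DMF, 40 °C
Reagents that add atoms: benzyl bromide, BrCc1ccccc1
Why: Carboxylate O-alkylation (SN2) is selective because hydrogencarbonate deprotonates only the strongly acidic carboxyl group and leaves the two chelated phenols neutral.

Step 6
Reactants: 8 benzyl 2,6-dihydroxy-4-methylbenzoate
Product: 10 benzyl 3-formyl-2,6-dihydroxy-4-methylbenzoate, via α-chloro ether 9 (not isolated)
Conditions: Cl2CHOMe (1.3 equiv), TiCl4 (2.5 equiv), CH2Cl2, −20 to 0 °C; then 1 M HCl, 0 °C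
Reagents that add atoms: dichloromethyl methyl ether, COC(Cl)Cl; water, O
Why: Rieche formylation (Friedel–Crafts attack of the chloro(methoxy)carbenium ion, then hydrolysis) can give only one regioisomer because the two free ring carbons are equivalent by symmetry, each ortho to one phenol and para to the other, and the first formyl group deactivates the ring against a second.

Step 7
Reactants: 10 benzyl 3-formyl-2,6-dihydroxy-4-methylbenzoate
Product: 11 benzyl 6-(benzyloxy)-3-formyl-2-hydroxy-4-methylbenzoate
Conditions: BnBr (1.05 equiv), K2CO3 (1.1 equiv), DMF, rt
Reagents that add atoms: benzyl bromide, BrCc1ccccc1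
Why: Williamson etherification should go to the 6-OH, which is para to the formyl group and has a free neighbouring position, while the 2-OH is buried between the formyl and ester groups and locked in a hydrogen bond to the aldehyde, the pattern known for 4-O-alkylation of 3-formyl-2,4-dihydroxybenzoates.

Step 8
Reactants: 11 benzyl 6-(benzyloxy)-3-formyl-2-hydroxy-4-methylbenzoate
Product: 12 4-(benzyloxy)-3-[(benzyloxy)carbonyl]-2-hydroxy-6-methylbenzoic acid
Conditions: NaClO2, NaH2PO4, 2-methyl-2-butene, t-BuOH–THF–H2O, 0 °C to rt
Reagents that add atoms: sodium chlorite, [Na+].[O-]Cl=O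
Why: Pinnick oxidation converts the aldehyde into the acid without touching the benzyl ether or benzyl ester, and the alkene scavenger removes HOCl before it can chlorinate the free ring position.

Step 9
Reactants: 12 4-(benzyloxy)-3-[(benzyloxy)carbonyl]-2-hydroxy-6-methylbenzoic acid; 6 6-[(benzyloxy)methyl]-5,7-dihydroxyisobenzofuran-1(3H)-one
Product: 14 depside benzyl 6-(benzyloxy)-3-({6-[(benzyloxy)methyl]-7-hydroxy-1-oxo-1,3-dihydroisobenzofuran-5-yl}oxycarbonyl)-2-hydroxy-4-methylbenzoate, via O-acylisourea 13 (not isolated)
Conditions: DCC (1.1 equiv), toluene–THF, 0 °C to rt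
Reagents that add atoms: none
Why: Carbodiimide-mediated esterification (depside coupling) should acylate only the 5-OH of 6, because the 7-OH is hydrogen-bonded to the lactone carbonyl and flanked on both sides, and the ring A phenol of 12, chelated between two carbonyl groups, does not compete.

Step 10
Reactants: 14 depside with free phenols on ring A and ring B
Product: 15 tribenzyl conneotricone (ring B phenol free)
Conditions: undivided cell, boron-doped diamond anode, Pt cathode, (CF3)2CHOH, Bu4NPF6 (0.1 M), 14 at 5 mM, constant current 2 mA cm−2, 2.2 F mol−1, 25 °C
Reagents that add atoms: none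
Why: Proposed new method: at the anode the ring B phenol should lose two electrons and a proton to give a phenoxonium ion that (CF3)2CHOH stabilises and does not trap, with the charge shared by the two blocked ortho carbons and the para carbon C4; the ring A phenol oxygen, held by the ester, adds to C4 and loss of the C4 proton restores the phenol, while the cathode turns the released protons into H2. The closest known reactions are anodic dehydrogenative phenol–arene and phenol–phenol cross-couplings in (CF3)2CHOH and the PhI(OAc)2-mediated para-attack of oxygen nucleophiles on phenols, and the step follows the oxidative depside-to-depsidone closure assumed in biosynthesis, but a preparative version on a depside has not been shown. The seven-membered dioxepinone ring closes by attack of oxygen on a cationic sp2 carbon, a 7-exo-trig closure when counted on the C3a=C4 bond, and it needs the lactone-like E rotamer of the aryl ester, which should be reachable because the ring A phenol can keep a hydrogen bond to the neighbouring CO2Bn carbonyl while the depside carbonyl turns toward the methyl group. No stereocentre is formed. Chemoselectivity requires ring B to be oxidised before ring A, which is expected because ring B carries one carbonyl group and two alkyl groups whereas the ring A phenol is flanked by two ester carbonyls, and regioselectivity is secured because C4 is the only unsubstituted carbon of ring B and lies para to its phenol. High dilution and a charge near 2 F per mol are set against intermolecular C–C coupling and against further oxidation of the p-aryloxyphenol product.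

Step 11
Reactants: 15 tribenzyl conneotricone
Product: 16 conneotricone
Conditions: H2 (1 atm), 10% Pd/C, EtOAc, rt, stopped after uptake of 3 equiv
Reagents that add atoms: none
Why: Catalytic hydrogenolysis cleaves the three PhCH2–O bonds (aryl benzyl ether, benzyl ester, alkyl benzyl ether) under neutral conditions that leave the depsidone ester and the phthalide intact.

**Compound list**

1 | atraric acid (methyl 2,4-dihydroxy-3,6-dimethylbenzoate) | COC(=O)c1c(C)cc(O)c(C)c1O | starting material
2 | methyl 2,4-diacetoxy-3,6-dimethylbenzoate | COC(=O)c1c(C)cc(OC(C)=O)c(C)c1OC(C)=O | intermediate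
3 | methyl 2,4-diacetoxy-3,6-bis(bromomethyl)benzoate | COC(=O)c1c(CBr)cc(OC(C)=O)c(CBr)c1OC(C)=O | intermediate
4 | methyl 2,4-diacetoxy-3,6-bis(acetoxymethyl)benzoate | COC(=O)c1c(COC(C)=O)cc(OC(C)=O)c(COC(C)=O)c1OC(C)=O | intermediate
5 | 5,7-dihydroxy-6-(hydroxymethyl)isobenzofuran-1(3H)-one (triol phthalide, not isolated) | O=C1OCc2cc(O)c(CO)c(O)c21 | intermediate
6 | 6-[(benzyloxy)methyl]-5,7-dihydroxyisobenzofuran-1(3H)-one | O=C1OCc2cc(O)c(COCc3ccccc3)c(O)c21 | intermediate
7 | 2,6-dihydroxy-4-methylbenzoic acid (p-orsellinic acid) | Cc1cc(O)c(C(=O)O)c(O)c1 | starting material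
8 | benzyl 2,6-dihydroxy-4-methylbenzoate | Cc1cc(O)c(C(=O)OCc2ccccc2)c(O)c1 | intermediate
9 | benzyl 3-[chloro(methoxy)methyl]-2,6-dihydroxy-4-methylbenzoate (α-chloro ether, racemic, not isolated) | Cc1cc(O)c(C(=O)OCc2ccccc2)c(O)c1C(Cl)OC | intermediate
10 | benzyl 3-formyl-2,6-dihydroxy-4-methylbenzoate | Cc1cc(O)c(C(=O)OCc2ccccc2)c(O)c1C=O | intermediate
11 | benzyl 6-(benzyloxy)-3-formyl-2-hydroxy-4-methylbenzoate | Cc1cc(OCc2ccccc2)c(C(=O)OCc2ccccc2)c(O)c1C=O | intermediate
12 | 4-(benzyloxy)-3-[(benzyloxy)carbonyl]-2-hydroxy-6-methylbenzoic acid | Cc1cc(OCc2ccccc2)c(C(=O)OCc2ccccc2)c(O)c1C(=O)O | intermediate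
13 | O-acylisourea of acid 12 and DCC (not isolated) | Cc1cc(OCc2ccccc2)c(C(=O)OCc2ccccc2)c(O)c1C(=O)OC(=NC3CCCCC3)NC3CCCCC3 | intermediate
14 | depside: benzyl 6-(benzyloxy)-3-({6-[(benzyloxy)methyl]-7-hydroxy-1-oxo-1,3-dihydroisobenzofuran-5-yl}oxycarbonyl)-2-hydroxy-4-methylbenzoate | Cc1cc(OCc4ccccc4)c(C(=O)OCc4ccccc4)c(O)c1C(=O)Oc1c(COCc4ccccc4)c(O)c2C(=O)OCc2c1 | intermediate
15 | tribenzyl conneotricone (benzyl ether on the ring A phenol, benzyl ester on the ring A carboxyl, benzyl ether on the ring B hydroxymethyl, ring B phenol free) | Cc1cc(OCc4ccccc4)c(C(=O)OCc4ccccc4)c2c1C(=O)Oc1c(COCc4ccccc4)c(O)c3c(c1O2)COC3=O | intermediate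
16 | conneotricone | Cc1cc(O)c(C(=O)O)c2c1C(=O)Oc1c(CO)c(O)c3c(c1O2)COC3=O | target

**Step count**

Total: 11 steps. Longest linear sequence: 7 steps (steps 1–4 then 9–11, or steps 5–8 then 9–11).

**Steps most likely to fail**

Step 10. Several processes may compete with the ring closure:
- The ester may stay in its extended rotamer, so that the phenoxonium ion is consumed by intermolecular C–C or C–O coupling.
- The oxidised phenol may lose a proton from the neighbouring CH2OBn group (o-quinone methide formation), leading to benzylic oxidation.
- The p-aryloxyphenol product may be oxidised further.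
- Ring A may be oxidised first.

The fallback sets out from phthalide 6 and comes back at 15. Bromine is introduced before the ester is made, because in 14 an electrophile would go to the free carbon of ring A. NBS (1.0 equiv, MeCN, 0 °C) should brominate 6 at C4, its only free ring carbon, to give 4-bromo-6-[(benzyloxy)methyl]-5,7-dihydroxyisobenzofuran-1(3H)-one F1. DCC coupling with acid 12 as in step 9 should give the bromodepside F2. An intramolecular Ullmann diaryl ether synthesis (CuI, picolinic acid, K3PO4 1.2 equiv, DMSO, 80 °C) then joins the phenoxide of ring A, the more acidic of the two phenols, to the brominated carbon and gives 15.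

Step 4. The benzylic cation may alkylate the free C4 position of another molecule (Friedel–Crafts self-condensation to oligomers) faster than the solvent captures it, and transesterification of the hindered acetates may stay incomplete. The fallback sets out from dibromide 3 and comes back at 6, making the ether by O-benzylation while the phenols stay masked. Ag2CO3 in acetone–H2O at rt should hydrolyse both bromides, the arm ortho to the ester lactonising, to give 5,7-diacetoxy-6-(hydroxymethyl)isobenzofuran-1(3H)-one F3. Benzyl 2,2,2-trichloroacetimidate with catalytic TfOH (CH2Cl2–cyclohexane, 0 °C) should then give 5,7-diacetoxy-6-[(benzyloxy)methyl]isobenzofuran-1(3H)-one F4. K2CO3 in MeOH at 0 °C followed by acidification removes the two aryl acetates and gives 6.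

Step 11. Hydrogenolysis may run past the alcohol stage: the ring B ArCH2–O bond of the hydroxymethyl group may be cleaved to a methyl group, or the phthalide CH2–O bond may open. The fallback sets out from 15 and comes back at 16 without a new compound. BCl3 with pentamethylbenzene as cation scavenger (CH2Cl2, −78 °C, then aqueous work-up) removes the benzyl groups as benzyl cations by Lewis acid cleavage, a non-reductive method that cannot reduce the ring B benzylic positions.

**Further compounds**

F1 | step 10 | 4-bromo-6-[(benzyloxy)methyl]-5,7-dihydroxyisobenzofuran-1(3H)-one | O=C1OCc2c(Br)c(O)c(COCc3ccccc3)c(O)c21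
F2 | step 10 | bromodepside: benzyl 6-(benzyloxy)-3-({4-bromo-6-[(benzyloxy)methyl]-7-hydroxy-1-oxo-1,3-dihydroisobenzofuran-5-yl}oxycarbonyl)-2-hydroxy-4-methylbenzoate | Cc1cc(OCc4ccccc4)c(C(=O)OCc4ccccc4)c(O)c1C(=O)Oc1c(COCc4ccccc4)c(O)c2C(=O)OCc2c1Br
F3 | step 4 | 5,7-diacetoxy-6-(hydroxymethyl)isobenzofuran-1(3H)-one | CC(=O)Oc1cc2COC(=O)c2c(OC(C)=O)c1CO
F4 | step 4 | 5,7-diacetoxy-6-[(benzyloxy)methyl]isobenzofuran-1(3H)-one | CC(=O)Oc1cc2COC(=O)c2c(OC(C)=O)c1COCc3ccccc3
F0 | step 11 | none | none
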